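## Retrosynthetic overview

1. Target 18 ⇐ hydrogenolysis of six benzyl ethers of 17 ⇐ oxidation of the C3–B bond of boronate 15 with retention.
2. The strategy rests on ring C of the upper unit: O1–C2–C3–C4 between C8a and C4a of ring A, with three contiguous all-trans centres (C2 ring B, C3 OH, C4 ring D). This is the pattern an ortho-quinone methide (O1, C8a, C4a, C4) gives with an (E)-alkene C2=C3, so ring C ⇐ methide 14 + (E)-styrylboronate 13, forming C3–C4 and O1–C2.
3. Methide 14 ⇐ benzhydrol 9 ⇐ 8-lithio-penta-O-benzylepicatechin + salicylaldehyde 6 (C4–C8 bond to ring D); rings D, E, F come intact from (−)-epicatechin.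
4. Boronate 13 ⇐ cross-metathesis of 4-acetoxystyrene with vinyl pinacolboronate, then deacetylation (the free alkynylphenol/hydrozirconation route is avoided because the phenol would quench the hydride catalyst).
5. Ring order: A, B and D/E/F are preformed; ring C is the only ring built, and it is built last.

Key step: step 7

Ring labels: upper unit A (benzo), B (4-hydroxyphenyl), C (pyran); lower unit D (benzo), E (catechol), F (pyran); atom numbers are flavan numbers within each unit.

Assumption: the (R)-configured phosphoric acid is taken as the antipode that leads to (4R) in step 7; if a test reaction shows the opposite sense, the (S)-acid is used with nothing else changed, and the two C4 series are diastereomers that should be separable.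

## Route

Step 1
Reactants: 1 (−)-epicatechin
Product: 2 5,7,3′,4′-tetra-O-benzyl-(−)-epicatechin
Conditions: BnBr (4.4 equiv), K2CO3, DMF, 0 °C → rt, under argon
Reagents that add atoms: benzyl bromide, BrCc1ccccc1
Why: Williamson etherification in which K2CO3 deprotonates only the four phenols, so the secondary 3-OH stays free and C2/C3 are untouched at room temperature.

Step 2
Reactants: 2 5,7,3′,4′-tetra-O-benzyl-(−)-epicatechin
Product: 4 3,5,7,3′,4′-penta-O-benzyl-(−)-epicatechin, via sodium 3-alkoxide 3 (not isolated)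
Conditions: NaH, BnBr, n-Bu4NI (cat.), THF/DMF, 0 °C → rt
Reagents that add atoms: benzyl bromide, BrCc1ccccc1
Why: Williamson ether synthesis on the secondary alkoxide; with no free phenol left, base-induced opening of ring F and epimerisation at C2 cannot occur.

Step 3
Reactants: 4 3,5,7,3′,4′-penta-O-benzyl-(−)-epicatechin
Product: 5 8-bromo-3,5,7,3′,4′-penta-O-benzyl-(−)-epicatechin
Conditions: NBS (1.05 equiv), CH2Cl2, −78 °C → rt
Reagents that add atoms: N-bromosuccinimide, O=C1CCC(=O)N1Br
Why: electrophilic aromatic bromination, which in benzylated flavan-3-ols is known to go to C8 of ring D in preference to C6.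

Step 4
Reactants: 5 8-bromo-3,5,7,3′,4′-penta-O-benzyl-(−)-epicatechin; 6 4-(benzyloxy)-2-hydroxybenzaldehyde
Product: 9 (4-benzyloxy-2-hydroxyphenyl)(penta-O-benzylepicatechin-8-yl)methanol, both carbinol epimers, via 8-lithio-penta-O-benzylepicatechin 7 (not isolated), via sodium 5-(benzyloxy)-2-formylphenolate 8 (not isolated)
Conditions: 5, t-BuLi (2.05 equiv), THF, −78 °C; separately 6, NaH (1.0 equiv), THF, 0 °C; phenolate added to the aryllithium, −78 → −20 °C; aq NH4Cl; chromatography on Et3N-washed silica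
Reagents that add atoms: none
Why: bromine–lithium exchange followed by 1,2-addition of the aryllithium to the aldehyde, whose phenol is carried as its sodium salt so that it cannot protonate the organolithium; the carbinol centre forms unselectively, which does not matter because it becomes trigonal in step 7.

Step 5
Reactants: 10 4-acetoxystyrene; 11 vinylboronic acid pinacol ester (2 equiv)
Product: 12 (E)-2-(4-acetoxyphenyl)vinylboronic acid pinacol ester
Conditions: RuCl2(H2IMes)(PCy3)(=CHPh) (second-generation Grubbs catalyst, 3 mol %), CH2Cl2, 40 °C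
Reagents that add atoms: none
Why: olefin cross-metathesis of a styrene with vinyl pinacolboronate, which is known to give the (E)-styrylboronate with loss of ethylene.

Step 6
Reactants: 12 (E)-2-(4-acetoxyphenyl)vinylboronic acid pinacol ester
Product: 13 (E)-2-(4-hydroxyphenyl)vinylboronic acid pinacol ester
Conditions: K2CO3 (0.3 equiv), MeOH, 0 °C; aq NH4Cl; used promptly
Reagents that add atoms: none
Why: base-catalysed transesterification of the aryl acetate with methanol, mild and brief enough to leave the alkenyl pinacolboronate and the (E)-geometry intact.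

Step 7
Reactants: 9 (4-benzyloxy-2-hydroxyphenyl)(penta-O-benzylepicatechin-8-yl)methanol; 13 (E)-2-(4-hydroxyphenyl)vinylboronic acid pinacol ester (1.5 equiv)
Product: 15 (2R,3R,4R)-7-benzyloxy-2-(4-hydroxyphenyl)-3-(pinacolboryl)-4-(penta-O-benzylepicatechin-8-yl)chroman, 2,3-trans-3,4-trans, via (E)-ortho-quinone methide 14 (not isolated)
Conditions: (R)-3,3′-bis(2,4,6-triisopropylphenyl)-1,1′-binaphthyl-2,2′-diyl hydrogen phosphate (10 mol %), 4 Å MS, PhMe/CH2Cl2, −20 → 0 °C
Reagents that add atoms: none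
Why: Proposed new method: the phosphoric acid dehydrates 9 to the (E)-ortho-quinone methide 14 and holds it by a hydrogen bond to the carbonyl oxygen while its phosphoryl oxygen binds the phenol of 13; the methide carbon C4 then attacks the boron-bearing alkene carbon (C3), charge builds at the benzylic C2 (stabilised by the 4-hydroxyphenyl ring and the adjacent C–B bond), and the ring A oxygen O1 collapses onto C2 in an asynchronous concerted inverse-demand oxa-[4+2] cycloaddition. The closest known reaction type is the chiral phosphoric acid-catalysed [4+2] cycloaddition of in situ ortho-quinone methides with hydroxystyrenes to 2,4-cis-chromans; an alkenylboronate has not been shown as the two-carbon partner. Ring C is closed in this six-membered [4+2] mode, C3–C4 and O1–C2 being formed in one event. C2/C3 trans follows from the retained (E)-alkene geometry, C2/C4 cis from the (E)-methide geometry together with endo placement of ring B (all three substituents equatorial, also the thermodynamic arrangement), and the absolute sense at C4 from the catalyst pocket, because the ring F stereocentres are too remote to decide. The step needs regioselectivity (C4 to the boron carbon, secured by the para-hydroxyphenyl donor), ring closure faster than loss of boron from the C2 cation (favoured by the weakly Lewis acidic pinacol ester, the intramolecular O1 nucleophile and sieves that keep water away), and catalyst-controlled facial selectivity.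

Step 8
Reactants: 15 (2R,3R,4R)-3-boryl chroman
Product: 17 (2S,3R,4R)-7-benzyloxy-2-(4-hydroxyphenyl)-4-(penta-O-benzylepicatechin-8-yl)chroman-3-ol, via 3-O-pinacolboryl borate ester 16 (not isolated)
Conditions: NaBO3·4H2O (5 equiv), THF/H2O, 0 °C → rt
Reagents that add atoms: sodium perborate (water of crystallisation omitted), [Na+].[O-]OB=O
Why: oxidation of a carbon–boron bond by peroxide addition to boron and 1,2-migration of C3 from boron to oxygen with retention, so the 3-OH takes the position of boron, trans to both aryl groups; the mild pH of perborate limits phenoxide-driven opening of ring C.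

Step 9
Reactants: 17 hexa-O-benzyl flavan-3-ol
Product: 18 (2R,3R)-2-(3,4-dihydroxyphenyl)-8-[(2S,3R,4R)-3,7-dihydroxy-2-(4-hydroxyphenyl)chroman-4-yl]chroman-3,5,7-triol, the target
Conditions: H2 (1 atm), Pd(OH)2/C, THF/MeOH/H2O, rt; filtration under argon, lyophilisation
Reagents that add atoms: none
Why: catalytic hydrogenolysis of the six benzyl ethers under the conditions standard for benzylated flavan-3-ol dimers, which leave the C4–C8 interflavan bond and the two benzylic C2–O1 bonds intact at atmospheric pressure.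

## Compound list

1 | (−)-epicatechin, (2R,3R) | Oc1cc(O)c2c(c1)O[C@H](c1ccc(O)c(O)c1)[C@H](O)C2 | starting material
2 | 5,7,3′,4′-tetra-O-benzyl-(−)-epicatechin | c1c(OCc9ccccc9)cc(OCc9ccccc9)c2c1O[C@H](c1ccc(OCc9ccccc9)c(OCc9ccccc9)c1)[C@H](O)C2 | intermediate
3 | sodium 3-alkoxide of 2 | c1c(OCc9ccccc9)cc(OCc9ccccc9)c2c1O[C@H](c1ccc(OCc9ccccc9)c(OCc9ccccc9)c1)[C@H]([O-])C2.[Na+] | intermediate (not isolated)
4 | 3,5,7,3′,4′-penta-O-benzyl-(−)-epicatechin | c1c(OCc9ccccc9)cc(OCc9ccccc9)c2c1O[C@H](c1ccc(OCc9ccccc9)c(OCc9ccccc9)c1)[C@H](OCc9ccccc9)C2 | intermediate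
5 | 8-bromo-3,5,7,3′,4′-penta-O-benzyl-(−)-epicatechin | Brc1c(OCc9ccccc9)cc(OCc9ccccc9)c2c1O[C@H](c1ccc(OCc9ccccc9)c(OCc9ccccc9)c1)[C@H](OCc9ccccc9)C2 | intermediate
6 | 4-(benzyloxy)-2-hydroxybenzaldehyde | O=Cc1ccc(OCc2ccccc2)cc1O | starting material
7 | 8-lithio-3,5,7,3′,4′-penta-O-benzylepicatechin | [Li]c1c(OCc9ccccc9)cc(OCc9ccccc9)c2c1O[C@H](c1ccc(OCc9ccccc9)c(OCc9ccccc9)c1)[C@H](OCc9ccccc9)C2 | intermediate (not isolated)
8 | sodium 5-(benzyloxy)-2-formylphenolate | [Na+].[O-]c1cc(OCc2ccccc2)ccc1C=O | intermediate (not isolated)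
9 | (4-benzyloxy-2-hydroxyphenyl)(penta-O-benzylepicatechin-8-yl)methanol, carbinol epimers | Oc1cc(OCc9ccccc9)ccc1C(O)c1c(OCc9ccccc9)cc(OCc9ccccc9)c2c1O[C@H](c1ccc(OCc9ccccc9)c(OCc9ccccc9)c1)[C@H](OCc9ccccc9)C2 | intermediate
10 | 4-acetoxystyrene | CC(=O)Oc1ccc(C=C)cc1 | starting material
11 | vinylboronic acid pinacol ester | C=CB1OC(C)(C)C(C)(C)O1 | starting material
12 | (E)-2-(4-acetoxyphenyl)vinylboronic acid pinacol ester | CC(=O)Oc1ccc(/C=C/B2OC(C)(C)C(C)(C)O2)cc1 | intermediate
13 | (E)-2-(4-hydroxyphenyl)vinylboronic acid pinacol ester | Oc1ccc(/C=C/B2OC(C)(C)C(C)(C)O2)cc1 | intermediate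
14 | (E)-ortho-quinone methide from 9 (ring D aryl anti to the carbonyl carbon) | O=C1C=C(OCc9ccccc9)C=C\C1=C/c1c(OCc9ccccc9)cc(OCc9ccccc9)c2c1O[C@H](c1ccc(OCc9ccccc9)c(OCc9ccccc9)c1)[C@H](OCc9ccccc9)C2 | intermediate (not isolated)
15 | (2R,3R,4R)-7-benzyloxy-2-(4-hydroxyphenyl)-3-(pinacolboryl)-4-(penta-O-benzylepicatechin-8-yl)chroman, all-trans (descriptors at C2 differ from the target only because boron ranks below carbon) | Oc1ccc([C@@H]2Oc3cc(OCc9ccccc9)ccc3[C@H](c3c(OCc9ccccc9)cc(OCc9ccccc9)c4c3O[C@H](c3ccc(OCc9ccccc9)c(OCc9ccccc9)c3)[C@H](OCc9ccccc9)C4)[C@H]2B3OC(C)(C)C(C)(C)O3)cc1 | intermediate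
16 | 3-O-pinacolboryl borate ester of 17 | Oc1ccc([C@@H]2Oc3cc(OCc9ccccc9)ccc3[C@H](c3c(OCc9ccccc9)cc(OCc9ccccc9)c4c3O[C@H](c3ccc(OCc9ccccc9)c(OCc9ccccc9)c3)[C@H](OCc9ccccc9)C4)[C@H]2OB3OC(C)(C)C(C)(C)O3)cc1 | intermediate (not isolated)
17 | (2S,3R,4R)-7-benzyloxy-2-(4-hydroxyphenyl)-4-(penta-O-benzylepicatechin-8-yl)chroman-3-ol, all-trans | Oc1ccc([C@@H]2Oc3cc(OCc9ccccc9)ccc3[C@H](c3c(OCc9ccccc9)cc(OCc9ccccc9)c4c3O[C@H](c3ccc(OCc9ccccc9)c(OCc9ccccc9)c3)[C@H](OCc9ccccc9)C4)[C@H]2O)cc1 | intermediate
18 | (2R,3R)-2-(3,4-dihydroxyphenyl)-8-[(2S,3R,4R)-3,7-dihydroxy-2-(4-hydroxyphenyl)chroman-4-yl]chroman-3,5,7-triol | Oc1ccc([C@@H]2Oc3cc(O)ccc3[C@H](c3c(O)cc(O)c4c3O[C@H](c3ccc(O)c(O)c3)[C@H](O)C4)[C@H]2O)cc1 | target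

## Summary and risks

Total step count: 9. Longest linear sequence: 7 steps (1, 2, 3, 4, 7, 8, 9).

Steps most likely to fail:

**Step 7.** The benzylic C2 cation may lose boron before O1 closes, which transfers the styryl group to C4 without forming ring C. Bond formation between the hindered methide carbon and the boron-bearing carbon may also be slow, and the catalyst may give poor facial selectivity. The fallback sets out from 9 and comes back at 17, using known steps only. The methide from 9 is trapped by commercial tert-butyl(4-ethynylphenoxy)dimethylsilane with FeCl3 (10 mol %) in CH2Cl2 at 0 °C, the known acid-catalysed [4+2] route from ortho-hydroxybenzyl alcohols and arylalkynes to 2,4-diaryl-4H-chromenes. This should give two C4 epimers, diastereomeric because of the homochiral lower unit and therefore separable; the (4R) epimer is the 4H-chromene F1. Hydroboration of its C2=C3 enol ether bond with BH3·SMe2 in THF puts boron on C3 and hydrogen on C2 from the face opposite the C4 aryl group, the known route from flav-2-enes to 2,3-trans-flavan-3-ols, giving the all-trans 3-boranyl flavan F2 (not isolated). NaOH/H2O2 converts it into the 4′-O-silyl flavan-3-ol F3, and n-Bu4NF/AcOH in THF removes the silyl ether to give 17. Control of C4 by a catalyst is given up; C2 and C3 follow from C4.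

**Step 8.** Oxidation may be slow because boron is shielded by the two flanking aryl groups, and the base may open ring C through the 4′-phenoxide, with loss of the C2 configuration or elimination across C2–C3. The fallback sets out from 15 and comes back at 18. The free 4′-phenol is capped first (BnBr, K2CO3, DMF, rt) to give the hepta-O-benzyl boronate F4. This can then be oxidised under forcing conditions (H2O2, NaOH, THF, 0 → 40 °C) to the hepta-O-benzyl flavan-3-ol F5, and hydrogenolysis under the conditions of step 9 removes seven benzyl ethers to give 18.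

**Step 4.** Addition may be incomplete because the sodium phenolate of the aldehyde is poorly soluble and weakly electrophilic, and the hindered aryllithium may be protonated or decompose on warming. The fallback sets out from 6 (with 5 as before) and comes back at 9. The phenol of 6 is silylated (t-BuMe2SiCl, imidazole, DMF) to give 4-(benzyloxy)-2-(tert-butyldimethylsilyloxy)benzaldehyde F6. The aryllithium 7, made from 5 as in step 4, adds to this soluble aldehyde at −78 °C to give the silyl-protected benzhydrol F7; silyl transfer to the new alkoxide would be harmless. n-Bu4NF buffered with AcOH in THF at 0 °C then gives 9.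

## Further compounds

F1 | step 7 | (4R)-7-benzyloxy-2-[4-(tert-butyldimethylsilyloxy)phenyl]-4-(penta-O-benzylepicatechin-8-yl)-4H-chromene | CC(C)(C)[Si](C)(C)Oc1ccc(C2=C[C@@H](c3c(OCc9ccccc9)cc(OCc9ccccc9)c4c3O[C@H](c3ccc(OCc9ccccc9)c(OCc9ccccc9)c3)[C@H](OCc9ccccc9)C4)c3ccc(OCc9ccccc9)cc3O2)cc1
F2 | step 7 | (2R,3R,4R)-3-boranyl-7-benzyloxy-2-[4-(tert-butyldimethylsilyloxy)phenyl]-4-(penta-O-benzylepicatechin-8-yl)chroman | CC(C)(C)[Si](C)(C)Oc1ccc([C@@H]2Oc3cc(OCc9ccccc9)ccc3[C@H](c3c(OCc9ccccc9)cc(OCc9ccccc9)c4c3O[C@H](c3ccc(OCc9ccccc9)c(OCc9ccccc9)c3)[C@H](OCc9ccccc9)C4)[C@H]2B)cc1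
F3 | step 7 | (2S,3R,4R)-7-benzyloxy-2-[4-(tert-butyldimethylsilyloxy)phenyl]-4-(penta-O-benzylepicatechin-8-yl)chroman-3-ol | CC(C)(C)[Si](C)(C)Oc1ccc([C@@H]2Oc3cc(OCc9ccccc9)ccc3[C@H](c3c(OCc9ccccc9)cc(OCc9ccccc9)c4c3O[C@H](c3ccc(OCc9ccccc9)c(OCc9ccccc9)c3)[C@H](OCc9ccccc9)C4)[C@H]2O)cc1
F4 | step 8 | (2R,3R,4R)-7-benzyloxy-2-(4-benzyloxyphenyl)-3-(pinacolboryl)-4-(penta-O-benzylepicatechin-8-yl)chroman | C(c9ccccc9)Oc1ccc([C@@H]2Oc3cc(OCc9ccccc9)ccc3[C@H](c3c(OCc9ccccc9)cc(OCc9ccccc9)c4c3O[C@H](c3ccc(OCc9ccccc9)c(OCc9ccccc9)c3)[C@H](OCc9ccccc9)C4)[C@H]2B3OC(C)(C)C(C)(C)O3)cc1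
F5 | step 8 | (2S,3R,4R)-7-benzyloxy-2-(4-benzyloxyphenyl)-4-(penta-O-benzylepicatechin-8-yl)chroman-3-ol | C(c9ccccc9)Oc1ccc([C@@H]2Oc3cc(OCc9ccccc9)ccc3[C@H](c3c(OCc9ccccc9)cc(OCc9ccccc9)c4c3O[C@H](c3ccc(OCc9ccccc9)c(OCc9ccccc9)c3)[C@H](OCc9ccccc9)C4)[C@H]2O)cc1
F6 | step 4 | 4-(benzyloxy)-2-(tert-butyldimethylsilyloxy)benzaldehyde | CC(C)(C)[Si](C)(C)Oc1cc(OCc2ccccc2)ccc1C=O
F7 | step 4 | [4-benzyloxy-2-(tert-butyldimethylsilyloxy)phenyl](penta-O-benzylepicatechin-8-yl)methanol, carbinol epimers | CC(C)(C)[Si](C)(C)Oc1cc(OCc9ccccc9)ccc1C(O)c1c(OCc9ccccc9)cc(OCc9ccccc9)c2c1O[C@H](c1ccc(OCc9ccccc9)c(OCc9ccccc9)c1)[C@H](OCc9ccccc9)C2
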